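**Plan**
Numbering: tetrahydrofuran O1, C2 (ring A), C3 and C4 (methyl groups), C5 (ring B). The para oxygen of ring B carries the chain Cβ(H)(CH3)–Cα(H)(OH)–ring C. Ts = 4-methylbenzenesulfonyl.
Enabling feature: C5 is a benzylic ether carbon para to the alkylated oxygen of ring B. Once the phenols of rings A and C are masked as tosylates, it is the only benzylic carbon that can ionise. Ring B at C5 is trans to the C4 methyl, which is the arrangement a cationic closure prefers.
Cuts: O1–C5 (last skeletal bond, closes the only new ring), C5–ring B (aryl Grignard + lactol), C2–ring A (arylzinc + meso anhydride), Cα–ring C (aryl Grignard + Weinreb amide), Cβ–O (Mitsunobu).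
Forward: the ring A/C2–C4 lactol and the ring B–side chain–ring C iodide are each made in five steps, sharing one tosylate building block. They are joined at C5, cyclised and deprotected.
Stereochemistry: C3/C4 come from ligand-controlled desymmetrisation of the meso anhydride and C2 from a CBS reduction. Cβ comes from ethyl (S)-lactate by inversion, Cα from a chelate-controlled reduction, and C5 from closure anti to the C4 methyl.

Key step: step 13

Ligand choice: the enantiomer of t-Bu-PHOX that gives the (2S,3R) keto acid of step 3 is fixed in a first screen, and the route is written for it.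

**Step 1**
Reactants: 1 4-iodo-2-methoxyphenol; 2 p-toluenesulfonyl chloride
Product: 3 4-iodo-2-methoxyphenyl 4-methylbenzenesulfonate
Conditions: Et3N, DMAP (5 mol %), CH2Cl2, 0 °C → rt
Reagents that add atoms: none
Why: Sulfonylation of a phenol under amine base is routine, and the tosyloxy group later acts as the electron-withdrawing mask that keeps the benzylic carbons of rings A and C from ionising.

**Step 2**
Reactants: 4 meso-2,3-dimethylsuccinic acid
Product: 5 cis-2,3-dimethylsuccinic anhydride ((3R,4S)-3,4-dimethyloxolane-2,5-dione)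
Conditions: AcCl (neat), reflux; concentrate
Reagents that add atoms: none
Why: Cyclodehydration of a 1,4-diacid with acetyl chloride closes the five-membered anhydride at about 50 °C, which is mild enough to leave the two methyl groups cis.

**Step 3**
Reactants: 3 4-iodo-2-methoxyphenyl 4-methylbenzenesulfonate; 5 cis-2,3-dimethylsuccinic anhydride
Product: 8 (2S,3R)-4-[3-methoxy-4-(tosyloxy)phenyl]-2,3-dimethyl-4-oxobutanoic acid, via aryllithium 6 (not isolated), via arylzinc triflate 7 (not isolated)
Conditions: 3 (1.6 equiv), n-BuLi, THF, −78 °C, 10 min; Zn(OTf)2, −78 °C → rt; then 5, [Rh(cod)Cl]2 (4 mol %), t-Bu-PHOX (8 mol %, the one enantiomer that gives 8), THF, 50 °C; 1 M HCl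
Reagents that add atoms: none
Why: Enantioselective acyl cross-coupling of a meso succinic anhydride with an arylzinc triflate made in situ under rhodium/phosphinooxazoline catalysis is known for this very anhydride, the chiral ligand deciding which of the two enantiotopic acyl–oxygen bonds the metal inserts into and so fixing C3 (R) and C4 (S) together without touching either C–H bond, while iodine–lithium exchange at −78 °C is faster than attack of butyllithium on an aryl sulfonate (the basis of aryne generation from 2-iodoaryl sulfonates) and zinc triflate tames the aryllithium at once.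

**Step 4**
Reactants: 8 (2S,3R)-4-[3-methoxy-4-(tosyloxy)phenyl]-2,3-dimethyl-4-oxobutanoic acid
Product: 9 methyl (2S,3R)-4-[3-methoxy-4-(tosyloxy)phenyl]-2,3-dimethyl-4-oxobutanoate
Conditions: TMSCHN2, toluene/MeOH 4:1, 0 °C
Reagents that add atoms: (trimethylsilyl)diazomethane, C[Si](C)(C)C=[N+]=[N-]
Why: O-Methylation of the acid with a diazoalkane needs no base, so the epimerisable centre next to the aryl ketone is untouched, and the ester makes the substrate compatible with borane.

**Step 5**
Reactants: 9 methyl (2S,3R)-4-[3-methoxy-4-(tosyloxy)phenyl]-2,3-dimethyl-4-oxobutanoate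
Product: 11 (3S,4R,5S)-5-[3-methoxy-4-(tosyloxy)phenyl]-3,4-dimethyloxolan-2-one (all-cis lactone), via hydroxy ester 10 (not isolated)
Conditions: Me-CBS (30 mol %, enantiomer as required for the S configuration at C2), BH3·SMe2, THF, −20 °C, slow addition of 9; MeOH; then TsOH·H2O (5 mol %), CH2Cl2, rt
Reagents that add atoms: none
Why: Corey–Bakshi–Shibata reduction, in which the aryl group takes the role of the large substituent and the oxazaborolidine enantiomer is chosen so that it sends hydride to the Re face and sets C2 as S (hydroxyl syn to the C3 methyl, against the Felkin–Anh bias of the substrate) under non-basic conditions that cannot epimerise C3, after which acid-catalysed transesterification closes the all-cis lactone and any material from the minor enantiomer of 9 ends up as a separable 4,5-trans diastereomer.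

**Step 6**
Reactants: 11 (3S,4R,5S)-5-[3-methoxy-4-(tosyloxy)phenyl]-3,4-dimethyloxolan-2-one
Product: 12 (3S,4R,5S)-5-[3-methoxy-4-(tosyloxy)phenyl]-3,4-dimethyloxolan-2-ol (lactol, anomer mixture)
Conditions: i-Bu2AlH (1.1 equiv), CH2Cl2, −78 °C; aq potassium sodium tartrate
Reagents that add atoms: none
Why: Partial reduction of a γ-lactone with one equivalent of i-Bu2AlH at −78 °C stops at the aluminium lactolate, aryl sulfonates are inert to it, and the new anomeric centre is of no consequence because it opens in step 12.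

**Step 7**
Reactants: 1 4-iodo-2-methoxyphenol; 13 ethyl (S)-lactate
Product: 14 ethyl (R)-2-(4-iodo-2-methoxyphenoxy)propanoate
Conditions: PPh3, DIAD, THF, 0 °C → rt
Reagents that add atoms: none
Why: Mitsunobu etherification of a secondary α-hydroxy ester with a phenol runs by clean SN2 inversion, so the (S)-lactate centre becomes the (R)-configured Cβ of the side chain.

**Step 8**
Reactants: 14 ethyl (R)-2-(4-iodo-2-methoxyphenoxy)propanoate
Product: 15 (R)-2-(4-iodo-2-methoxyphenoxy)-N-methoxy-N-methylpropanamide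
Conditions: MeNH(OMe)·HCl, AlMe3, CH2Cl2, 0 °C → rt
Reagents that add atoms: N,O-dimethylhydroxylamine hydrochloride, CNOC.Cl
Why: Weinreb aminolysis of an ester with the aluminium amide is too weakly basic to racemise the α-aryloxy centre and, unlike a magnesium amide protocol, cannot exchange the aryl iodide.

**Step 9**
Reactants: 3 4-iodo-2-methoxyphenyl 4-methylbenzenesulfonate; 15 (R)-2-(4-iodo-2-methoxyphenoxy)-N-methoxy-N-methylpropanamide
Product: 17 (R)-2-(4-iodo-2-methoxyphenoxy)-1-[3-methoxy-4-(tosyloxy)phenyl]propan-1-one, via arylmagnesium chloride 16 (not isolated)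
Conditions: 3 (1.3 equiv), i-PrMgCl·LiCl (1.25 equiv), THF, −20 °C; then 15, −20 → 0 °C; aq NH4Cl
Reagents that add atoms: none
Why: Weinreb ketone synthesis, in which low-temperature iodine–magnesium exchange tolerates the aryl sulfonate, the chelated tetrahedral adduct blocks over-addition and shields Cβ from enolisation until the neutral quench, and the sulfonate-stabilised arylmagnesium has no driving force to exchange with the more electron-rich iodide of 15.

**Step 10**
Reactants: 17 (R)-2-(4-iodo-2-methoxyphenoxy)-1-[3-methoxy-4-(tosyloxy)phenyl]propan-1-one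
Product: 18 (1S,2R)-2-(4-iodo-2-methoxyphenoxy)-1-[3-methoxy-4-(tosyloxy)phenyl]propan-1-ol (erythro)
Conditions: Zn(BH4)2, Et2O/CH2Cl2, −78 → −20 °C; aq NH4Cl
Reagents that add atoms: none
Why: Cram-chelate-controlled hydride reduction of an α-alkoxy ketone, in which divalent zinc should hold the carbonyl oxygen and the aryloxy oxygen (helped by the neighbouring methoxy group) in a five-membered chelate so that hydride arrives from the side of the Cβ hydrogen rather than the Cβ methyl and gives the anti (erythro) 1S,2R alcohol.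

**Step 11**
Reactants: 18 (1S,2R)-2-(4-iodo-2-methoxyphenoxy)-1-[3-methoxy-4-(tosyloxy)phenyl]propan-1-ol
Product: 19 4-[(1S,2R)-1-(tert-butyldimethylsilyloxy)-2-(4-iodo-2-methoxyphenoxy)propyl]-2-methoxyphenyl 4-methylbenzenesulfonate
Conditions: TBSOTf, 2,6-lutidine, CH2Cl2, 0 °C
Reagents that add atoms: tert-butyldimethylsilyl triflate, CC(C)(C)[Si](C)(C)OS(=O)(=O)C(F)(F)F
Why: Silylation of a hindered secondary alcohol with the silyl triflate and a hindered pyridine base is standard, breaks no bond at Cα, and removes the only acidic proton before metalation.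

**Step 12**
Reactants: 19 silyl ether iodide (ring B–side chain–ring C); 12 lactol (ring A/C2–C4)
Product: 22 (1S,2R,3S,4RS)-1-[3-methoxy-4-(tosyloxy)phenyl]-4-{4-[(1S,2R)-1-(tert-butyldimethylsilyloxy)-1-(3-methoxy-4-(tosyloxy)phenyl)propan-2-yl]oxy-3-methoxyphenyl}-2,3-dimethylbutane-1,4-diol (both C5 epimers), via ring B arylmagnesium chloride 20 (not isolated), via chloromagnesium lactolate 21 (not isolated)
Conditions: 19 (1.3 equiv), i-PrMgCl·LiCl, THF, 0 °C → rt; separately 12, t-BuMgCl (1.0 equiv), THF, −40 °C; combine, −40 °C → rt; aq NH4Cl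
Reagents that add atoms: none
Why: Addition of an aryl Grignard reagent to a lactol through its open hydroxy-aldehyde form is a standard way to 1,4-diols, iodine–magnesium exchange with i-PrMgCl·LiCl tolerates the aryl sulfonate and the silyl ether, t-BuMgCl serves as a non-nucleophilic sacrificial base so that none of 20 is spent on the lactol proton, and the new C5 carbinol may form as any mixture because the next step erases it.

**Step 13**
Reactants: 22 1,4-diol (both C5 epimers)
Product: 23 (2S,3R,4S,5S)-2-[3-methoxy-4-(tosyloxy)phenyl]-5-{4-[(1S,2R)-1-(tert-butyldimethylsilyloxy)-1-(3-methoxy-4-(tosyloxy)phenyl)propan-2-yl]oxy-3-methoxyphenyl}-3,4-dimethyloxolane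
Conditions: BF3·OEt2 (1.2 equiv), CH2Cl2, −78 → −20 °C; aq NaHCO3
Reagents that add atoms: none
Why: BF3 binds the C5 hydroxyl of either epimer and expels it, because only this carbinol is para to an alkoxy donor (the ring B oxygen that carries the side chain), and the planar p-alkoxybenzyl cation that results no longer remembers the C5 configuration. The C2 hydroxyl, whose own C–O bond is never broken, adds to the cation and forms O1–C5, which is the known acid-promoted cyclodehydration of 1,4-diarylbutane-1,4-diols to 2,5-diaryltetrahydrofurans. The ring closes in the 5-exo-trig mode, counted on the quinoid resonance form in which the C5=C1' bond lies outside the new ring. C5 is set by the C4 stereocentre: oxygen approaches the cation face anti to the C4 methyl, which places ring B trans to that methyl and opposite to the C2 aryl and both methyl groups, and because the ether can re-ionise at C5 any cis product should drain to the same, far less crowded isomer. The step needs site selectivity among three benzylic C–O bonds, and the tosyloxy groups secure it by making rings A and C too electron-poor to support a cation at C2 or Cα, so C2, C3, C4, Cα and Cβ stay as made. Low temperature and short contact keep the silyl ether on and suppress proton loss from C4 and Friedel–Crafts attack by ring A.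

**Step 14**
Reactants: 23 bis-tosyl mono-silyl tetrahydrofuran
Product: 24 (2S,3R,4S,5S)-2-[3-methoxy-4-(tosyloxy)phenyl]-5-{4-[(1S,2R)-1-hydroxy-1-(3-methoxy-4-(tosyloxy)phenyl)propan-2-yl]oxy-3-methoxyphenyl}-3,4-dimethyloxolane
Conditions: Bu4NF, AcOH (1:1), THF, 0 °C → rt
Reagents that add atoms: none
Why: Fluoride-induced cleavage of the Si–O bond is driven by the strong Si–F bond, acetic acid buffers the alkoxide so that the aryl sulfonates stay on, and doing this while rings A and C are still electron-poor keeps every benzylic C–O bond safe.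

**Step 15**
Reactants: 24 bis-tosylate alcohol
Product: 25 4-[(2S,3R,4S,5S)-5-{4-[(1S,2R)-1-hydroxy-1-(4-hydroxy-3-methoxyphenyl)propan-2-yl]oxy-3-methoxyphenyl}-3,4-dimethyloxolan-2-yl]-2-methoxyphenol (CNP0171079.3)
Conditions: Mg turnings, MeOH/THF, rt, sonication; aq NH4Cl
Reagents that add atoms: none
Why: Reductive cleavage of aryl tosylates by magnesium in methanol (single-electron transfer into the sulfonate, S–O scission to phenoxide and sulfinate) is a known mild deprotection that needs neither acid nor hot alkali, so C2 and Cα, which become p-hydroxybenzylic only now, are not exposed to conditions that open quinone methide pathways.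

**Compound list**
1 | 4-iodo-2-methoxyphenol | COc1cc(I)ccc1O | starting material
2 | p-toluenesulfonyl chloride | Cc1ccc(S(Cl)(=O)=O)cc1 | starting material
3 | 4-iodo-2-methoxyphenyl 4-methylbenzenesulfonate | COc1cc(I)ccc1OS(=O)(=O)c1ccc(C)cc1 | intermediate
4 | meso-2,3-dimethylsuccinic acid | OC(=O)[C@H](C)[C@H](C)C(=O)O | starting material
5 | cis-2,3-dimethylsuccinic anhydride | O=C1OC(=O)[C@H](C)[C@@H]1C | intermediate
6 | [3-methoxy-4-(tosyloxy)phenyl]lithium | COc1cc([Li])ccc1OS(=O)(=O)c1ccc(C)cc1 | intermediate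
7 | [3-methoxy-4-(tosyloxy)phenyl]zinc triflate | COc1cc([Zn]OS(=O)(=O)C(F)(F)F)ccc1OS(=O)(=O)c1ccc(C)cc1 | intermediate
8 | (2S,3R)-4-[3-methoxy-4-(tosyloxy)phenyl]-2,3-dimethyl-4-oxobutanoic acid | COc1cc(C(=O)[C@H](C)[C@H](C)C(=O)O)ccc1OS(=O)(=O)c1ccc(C)cc1 | intermediate
9 | methyl (2S,3R)-4-[3-methoxy-4-(tosyloxy)phenyl]-2,3-dimethyl-4-oxobutanoate | COc1cc(C(=O)[C@H](C)[C@H](C)C(=O)OC)ccc1OS(=O)(=O)c1ccc(C)cc1 | intermediate
10 | methyl (2S,3R,4S)-4-hydroxy-4-[3-methoxy-4-(tosyloxy)phenyl]-2,3-dimethylbutanoate | COc1cc([C@@H](O)[C@H](C)[C@H](C)C(=O)OC)ccc1OS(=O)(=O)c1ccc(C)cc1 | intermediate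
11 | (3S,4R,5S)-5-[3-methoxy-4-(tosyloxy)phenyl]-3,4-dimethyloxolan-2-one | COc1cc([C@H]2OC(=O)[C@@H](C)[C@H]2C)ccc1OS(=O)(=O)c1ccc(C)cc1 | intermediate
12 | (3S,4R,5S)-5-[3-methoxy-4-(tosyloxy)phenyl]-3,4-dimethyloxolan-2-ol (anomer mixture) | COc1cc([C@H]2OC(O)[C@@H](C)[C@H]2C)ccc1OS(=O)(=O)c1ccc(C)cc1 | intermediate
13 | ethyl (S)-lactate | C[C@H](O)C(=O)OCC | starting material
14 | ethyl (R)-2-(4-iodo-2-methoxyphenoxy)propanoate | COc1cc(I)ccc1O[C@H](C)C(=O)OCC | intermediate
15 | (R)-2-(4-iodo-2-methoxyphenoxy)-N-methoxy-N-methylpropanamide | COc1cc(I)ccc1O[C@H](C)C(=O)N(C)OC | intermediate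
16 | [3-methoxy-4-(tosyloxy)phenyl]magnesium chloride | COc1cc([Mg]Cl)ccc1OS(=O)(=O)c1ccc(C)cc1 | intermediate
17 | (R)-2-(4-iodo-2-methoxyphenoxy)-1-[3-methoxy-4-(tosyloxy)phenyl]propan-1-one | COc1cc(I)ccc1O[C@H](C)C(=O)c1ccc(OS(=O)(=O)c2ccc(C)cc2)c(OC)c1 | intermediate
18 | (1S,2R)-2-(4-iodo-2-methoxyphenoxy)-1-[3-methoxy-4-(tosyloxy)phenyl]propan-1-ol | COc1cc(I)ccc1O[C@H](C)[C@@H](O)c1ccc(OS(=O)(=O)c2ccc(C)cc2)c(OC)c1 | intermediate
19 | tert-butyldimethylsilyl ether of 18 | COc1cc(I)ccc1O[C@H](C)[C@@H](O[Si](C)(C)C(C)(C)C)c1ccc(OS(=O)(=O)c2ccc(C)cc2)c(OC)c1 | intermediate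
20 | ring B arylmagnesium chloride derived from 19 | COc1cc([Mg]Cl)ccc1O[C@H](C)[C@@H](O[Si](C)(C)C(C)(C)C)c1ccc(OS(=O)(=O)c2ccc(C)cc2)c(OC)c1 | intermediate
21 | chloromagnesium lactolate of 12 | COc1cc([C@H]2OC(O[Mg]Cl)[C@@H](C)[C@H]2C)ccc1OS(=O)(=O)c1ccc(C)cc1 | intermediate
22 | 1,4-diol, bis-tosyl, mono-silyl, both C5 epimers | COc1cc([C@@H](O)[C@H](C)[C@H](C)C(O)c2ccc(O[C@H](C)[C@@H](O[Si](C)(C)C(C)(C)C)c3ccc(OS(=O)(=O)c4ccc(C)cc4)c(OC)c3)c(OC)c2)ccc1OS(=O)(=O)c1ccc(C)cc1 | intermediate
23 | (2S,3R,4S,5S)-tetrahydrofuran, bis-tosyl, mono-silyl | COc1cc([C@H]2O[C@H](c3ccc(O[C@H](C)[C@@H](O[Si](C)(C)C(C)(C)C)c4ccc(OS(=O)(=O)c5ccc(C)cc5)c(OC)c4)c(OC)c3)[C@@H](C)[C@H]2C)ccc1OS(=O)(=O)c1ccc(C)cc1 | intermediate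
24 | (2S,3R,4S,5S)-tetrahydrofuran, bis-tosyl, free Cα alcohol | COc1cc([C@H]2O[C@H](c3ccc(O[C@H](C)[C@@H](O)c4ccc(OS(=O)(=O)c5ccc(C)cc5)c(OC)c4)c(OC)c3)[C@@H](C)[C@H]2C)ccc1OS(=O)(=O)c1ccc(C)cc1 | intermediate
25 | CNP0171079.3 | COc1cc([C@H]2O[C@H](c3ccc(O[C@H](C)[C@@H](O)c4ccc(O)c(OC)c4)c(OC)c3)[C@@H](C)[C@H]2C)ccc1O | target

**Step count**
Total step count: 15.
Longest linear sequence: 9 steps (for example steps 7, 8, 9, 10, 11, 12, 13, 14, 15; the ring A branch through steps 1, 3, 4, 5, 6 is equally long).

**Steps most likely to fail**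

Step 3.
- What may go wrong: slow turnover or eroded enantioselection of the rhodium catalyst with a sulfonate-bearing arylzinc, or attack of the organolithium on the sulfonate during the exchange.
- The fallback sets out from 5 and comes back at 9. It separates desymmetrisation from C–C bond formation.
- Alkaloid-catalysed methanolysis of 5 ((DHQD)2AQN or its pseudoenantiomer (DHQ)2AQN, whichever gives this antipode; MeOH, Et2O, −20 °C) should give the half-ester (2R,3S)-4-methoxy-2,3-dimethyl-4-oxobutanoic acid F1.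
- EtSH, EDC·HCl and DMAP turn it into the thioester methyl (2S,3R)-4-(ethylsulfanyl)-2,3-dimethyl-4-oxobutanoate F2.
- Zinc insertion into 3 (Zn dust, LiCl, THF, 40 °C) gives [3-methoxy-4-(tosyloxy)phenyl]zinc iodide F3.
- Fukuyama coupling of F2 with F3 (PdCl2(PPh3)2, THF/toluene, rt) gives 9 directly. Steps 3 and 4 are both replaced and no organolithium meets the sulfonate.

Step 5.
- What may go wrong: poor facial selectivity, because the catalyst has to override the Felkin–Anh preference of the substrate and the branched alkyl group competes with the aryl group for the role of large substituent.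
- The fallback sets out from 9 and comes back at 11. It accepts the substrate bias and then inverts C2.
- Li(s-Bu)3BH (THF, −78 °C) should give, after spontaneous lactonisation, the 4,5-trans lactone (3S,4R,5R)-5-[3-methoxy-4-(tosyloxy)phenyl]-3,4-dimethyloxolan-2-one F4.
- Me2NH·HCl/AlMe3 opens it to the hydroxy amide (2S,3R,4R)-4-hydroxy-4-[3-methoxy-4-(tosyloxy)phenyl]-N,N,2,3-tetramethylbutanamide F5.
- MsCl/Et3N (CH2Cl2, −20 °C) gives its methanesulfonate F6.
- On warming in aqueous THF the amide oxygen displaces the benzylic sulfonate from the rear (5-exo-tet, inversion). The iminium lactone then hydrolyses to 11.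

Step 10.
- What may go wrong: weak chelation by the poorly basic aryl ether oxygen, so that open-chain Felkin–Anh attack competes and the erythro/threo selectivity collapses.
- The fallback sets out from 17 and comes back at 18. It uses the non-chelate pathway on purpose and then inverts Cα.
- Li(s-Bu)3BH (THF, −78 °C) should give the threo alcohol (1R,2R)-2-(4-iodo-2-methoxyphenoxy)-1-[3-methoxy-4-(tosyloxy)phenyl]propan-1-ol F7.
- Mitsunobu reaction with 4-nitrobenzoic acid (PPh3, DIAD, toluene) should proceed as an SN2 process, since the tosyloxy ring disfavours a benzylic cation. It gives the inverted ester (1S,2R)-2-(4-iodo-2-methoxyphenoxy)-1-[3-methoxy-4-(tosyloxy)phenyl]propyl 4-nitrobenzoate F8.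
- K2CO3 in MeOH at 0 °C releases 18.

**Further compounds**
F1 | step 3 | (2R,3S)-4-methoxy-2,3-dimethyl-4-oxobutanoic acid | OC(=O)[C@H](C)[C@H](C)C(=O)OC
F2 | step 3 | methyl (2S,3R)-4-(ethylsulfanyl)-2,3-dimethyl-4-oxobutanoate | CCSC(=O)[C@H](C)[C@H](C)C(=O)OC
F3 | step 3 | [3-methoxy-4-(tosyloxy)phenyl]zinc iodide | COc1cc([Zn]I)ccc1OS(=O)(=O)c1ccc(C)cc1
F4 | step 5 | (3S,4R,5R)-5-[3-methoxy-4-(tosyloxy)phenyl]-3,4-dimethyloxolan-2-one | COc1cc([C@@H]2OC(=O)[C@@H](C)[C@H]2C)ccc1OS(=O)(=O)c1ccc(C)cc1
F5 | step 5 | (2S,3R,4R)-4-hydroxy-4-[3-methoxy-4-(tosyloxy)phenyl]-N,N,2,3-tetramethylbutanamide | COc1cc([C@H](O)[C@H](C)[C@H](C)C(=O)N(C)C)ccc1OS(=O)(=O)c1ccc(C)cc1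
F6 | step 5 | methanesulfonate of F5 | COc1cc([C@H](OS(C)(=O)=O)[C@H](C)[C@H](C)C(=O)N(C)C)ccc1OS(=O)(=O)c1ccc(C)cc1
F7 | step 10 | (1R,2R)-2-(4-iodo-2-methoxyphenoxy)-1-[3-methoxy-4-(tosyloxy)phenyl]propan-1-ol | COc1cc(I)ccc1O[C@H](C)[C@H](O)c1ccc(OS(=O)(=O)c2ccc(C)cc2)c(OC)c1
F8 | step 10 | (1S,2R)-2-(4-iodo-2-methoxyphenoxy)-1-[3-methoxy-4-(tosyloxy)phenyl]propyl 4-nitrobenzoate | COc1cc(I)ccc1O[C@H](C)[C@@H](OC(=O)c1ccc(cc1)[N+](=O)[O-])c1ccc(OS(=O)(=O)c2ccc(C)cc2)c(OC)c1
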